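**Plan**

1. The retrosynthesis first cuts the depside C(=O)–O bond between the ring A carbonyl and O4 of ring B, then the O2–methyl bond of ring B, and strips the masks (two dioxolanes, a tert-butyl ester, a benzyl ether).
2. Ring B (benzoic acid numbering) has oxygen on C2 and C4 and carbon branches on C1 (carboxyl) and C6 (the CH2 of the oxoheptyl arm). That is the pattern of a 3,5,7-triketo ester folded by a C1–C6 aldol, so the C1–C6 bond is cut and the three ketones are stored in a 2,6-disubstituted 4-pyrone.
3. The pyrone arises from 2,6-dimethyl-4H-pyran-4-one by two lateral C–C bond formations (hexanoyl on one methyl, tert-butoxycarbonyl on the other). Ring A is bought as methyl orsellinate and only its C6 methyl is acylated.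
4. Forward: pyrone (steps 1–3), ring B by pyrone opening and aldol aromatisation (step 4), ring A acid (steps 5–8), depside bond (step 9), O2 methylation, hydrogenolysis and acidic unmasking (steps 10–12).
5. Stereochemistry: the target has no stereocentre; the two in the transient aldol of step 4 are erased on aromatisation.

Key step: step 4

Remark: N-methoxy-N-methylhexanamide serves as the hexanoyl donor in both lateral acylations because its chelated adduct needs no second equivalent of carbanion; it is taken as a catalogue reagent.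

**Route**

Step 1
Reactants: 1 2,6-dimethyl-4H-pyran-4-one; 2 N-methoxy-N-methylhexanamide
Product: 3 2-methyl-6-(2-oxoheptyl)-4H-pyran-4-one
Conditions: LiN(SiMe3)2 (1.1 equiv), THF, −78 °C; then 2, −78 → −20 °C; aq. NH4Cl
Reagents that add atoms: none
Why: Lateral (vinylogous) deprotonation of one pyrone methyl gives a dienolate that is C-acylated by the Weinreb amide, whose lithium-chelated tetrahedral adduct survives until the quench and so prevents over-addition and acylation of the second methyl (Weinreb ketone synthesis on a laterally metalated 4-pyrone).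

Step 2
Reactants: 3 2-methyl-6-(2-oxoheptyl)-4H-pyran-4-one; 4 ethylene glycol
Product: 5 2-methyl-6-[(2-pentyl-1,3-dioxolan-2-yl)methyl]-4H-pyran-4-one
Conditions: ethylene glycol (5 equiv), p-TsOH·H2O (cat.), benzene, reflux, Dean–Stark
Reagents that add atoms: none
Why: Acid-catalysed ketalisation with azeotropic removal of water should convert only the side-chain ketone, because the ring carbonyl is a vinylogous ester on both sides and does not form ketals.

Step 3
Reactants: 5 2-methyl-6-[(2-pentyl-1,3-dioxolan-2-yl)methyl]-4H-pyran-4-one; 6 di-tert-butyl dicarbonate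
Product: 7 tert-butyl 2-[4-oxo-6-[(2-pentyl-1,3-dioxolan-2-yl)methyl]-4H-pyran-2-yl]acetate
Conditions: LiN(SiMe3)2 (2.1 equiv), THF, −78 °C; then Boc2O (1.05 equiv), −78 → −40 °C; aq. NH4Cl
Reagents that add atoms: none
Why: Kinetic lateral deprotonation should take place at the unhindered methyl and not at the neopentyl-like methylene beside the ketal, and the dienolate undergoes Claisen-type C-alkoxycarbonylation by the dicarbonate, the second equivalent of base storing the more acidic product as its enolate against a second acylation.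

Step 4
Reactants: 7 tert-butyl 2-[4-oxo-6-[(2-pentyl-1,3-dioxolan-2-yl)methyl]-4H-pyran-2-yl]acetate
Product: 10 tert-butyl 2,4-dihydroxy-6-[(2-pentyl-1,3-dioxolan-2-yl)methyl]benzoate, via triketo ester 8 (not isolated), via cyclic aldol 9 (not isolated)
Conditions: KOH (1 M aq., 5 equiv), THF, argon, 0 °C → rt; then aq. NaH2PO4 to pH 6
Reagents that add atoms: none
Why: Hydroxide adds in conjugate fashion to C6 of the pyrone, the ring carbon remote from the ionised acetate arm, and retro-oxa-Michael cleavage of the C6–O1 bond unravels the heterocycle to the enolates of triketo ester 8, in which pyrone carbons C2, C4 and C6 have become the C3, C5 and C7 ketones. The C2 methylene of 8, doubly activated by the ester and the C3 ketone, then adds to the C7 ketone to give aldol 9, and loss of the tertiary hydroxyl as water followed by enolisation of the two remaining ring ketones delivers the arene, so that the water taken up in the opening is given back and the step is a net isomerisation. The closest known reaction type is the base-induced opening of 4-pyrones to 1,3,5-triketones joined to the biomimetic aldol cyclisation of 3,5,7-triketo esters to 2,4-dihydroxy-6-alkylbenzoates. Ring B closes through the new C1–C6 bond (benzoate numbering; C2–C7 of the chain) in a 6-(enolendo)-exo-trig aldol, and no stereocentre survives because the two formed in 9 are erased on aromatisation. The step needs this aldol fold to win over Claisen closure onto the ester (an acylphloroglucinol), lactonisation to a 2-pyrone and an aldol from the other chain end: the tert-butyl ester is too hindered and too poor an acyl donor to be attacked, and the dioxolane leaves C8 singly activated and neopentyl-like while keeping the fourth ketone out of play, so only the C2 carbanion and the C7 carbonyl can meet.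

Step 5
Reactants: 11 methyl 2,4-dihydroxy-6-methylbenzoate
Product: 13 methyl 2-(benzyloxy)-4-methoxy-6-methylbenzoate, via methyl 2-hydroxy-4-methoxy-6-methylbenzoate 12 (not isolated)
Conditions: MeI (1.0 equiv), K2CO3 (3 equiv), DMF, rt; then BnBr (1.3 equiv), 60 °C
Reagents that add atoms: iodomethane, CI; benzyl bromide, BrCc1ccccc1
Why: Two Williamson etherifications run in sequence, the free and more acidic C4 hydroxyl being methylated at room temperature, whereas the C2 hydroxyl, hydrogen-bonded to the ester carbonyl, reacts only on heating and then takes the benzyl group.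

Step 6
Reactants: 13 methyl 2-(benzyloxy)-4-methoxy-6-methylbenzoate; 2 N-methoxy-N-methylhexanamide
Product: 14 methyl 2-(benzyloxy)-4-methoxy-6-(2-oxoheptyl)benzoate
Conditions: LiN(iPr)2 (1.2 equiv), THF, −78 °C; then 2 (1.2 equiv), −78 → −40 °C; aq. NH4Cl
Reagents that add atoms: none
Why: Lateral lithiation of the ortho-toluate gives the ester-stabilised benzylic anion, which adds to the Weinreb amide to form a chelated adduct that releases the ketone only on quench, so neither double addition nor enolate closure to an isocoumarin should take place (Weinreb ketone synthesis).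

Step 7
Reactants: 14 methyl 2-(benzyloxy)-4-methoxy-6-(2-oxoheptyl)benzoate; 4 ethylene glycol
Product: 15 methyl 2-(benzyloxy)-4-methoxy-6-[(2-pentyl-1,3-dioxolan-2-yl)methyl]benzoate
Conditions: ethylene glycol (5 equiv), p-TsOH·H2O (cat.), benzene, reflux, Dean–Stark
Reagents that add atoms: none
Why: Acid-catalysed ketalisation masks the ketone, which would otherwise close onto the activated carboxyl as an isocoumarin in later steps, while the hindered methyl ester and the benzyl ether are inert.

Step 8
Reactants: 15 methyl 2-(benzyloxy)-4-methoxy-6-[(2-pentyl-1,3-dioxolan-2-yl)methyl]benzoate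
Product: 16 2-(benzyloxy)-4-methoxy-6-[(2-pentyl-1,3-dioxolan-2-yl)methyl]benzoic acid
Conditions: KOH (10 equiv), DMSO/H2O (4:1), 90 °C; then 1 M HCl to pH 3–4 at 0 °C, immediate extraction
Reagents that add atoms: potassium hydroxide, [K+].[OH-]
Why: Saponification (BAc2) of the di-ortho-substituted methyl ester needs poorly solvated hydroxide in hot aqueous DMSO, conditions to which the dioxolane and the benzyl ether are stable.

Step 9
Reactants: 16 2-(benzyloxy)-4-methoxy-6-[(2-pentyl-1,3-dioxolan-2-yl)methyl]benzoic acid; 10 tert-butyl 2,4-dihydroxy-6-[(2-pentyl-1,3-dioxolan-2-yl)methyl]benzoate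
Product: 18 tert-butyl 4-{[2-(benzyloxy)-4-methoxy-6-[(2-pentyl-1,3-dioxolan-2-yl)methyl]benzoyl]oxy}-2-hydroxy-6-[(2-pentyl-1,3-dioxolan-2-yl)methyl]benzoate, via acid chloride 17 (not isolated)
Conditions: Me2C=C(Cl)NMe2 (1.1 equiv), CH2Cl2, 0 °C → rt; then 10 (1.0 equiv), Et3N (2.5 equiv), DMAP (0.1 equiv), 0 °C → rt
Reagents that add atoms: none
Why: The Ghosez reagent makes the acid chloride without free HCl, so the dioxolane survives, and DMAP-catalysed acyl transfer (nucleophilic catalysis of an acid chloride esterification) should go to the C4 hydroxyl of 10, the more acidic and unencumbered one, while the C2 hydroxyl is tied in a hydrogen bond to the tert-butyl ester carbonyl.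

Step 10
Reactants: 18 the C2-hydroxy depside from step 9
Product: 19 tert-butyl 4-{[2-(benzyloxy)-4-methoxy-6-[(2-pentyl-1,3-dioxolan-2-yl)methyl]benzoyl]oxy}-2-methoxy-6-[(2-pentyl-1,3-dioxolan-2-yl)methyl]benzoate
Conditions: MeI (5 equiv), K2CO3 (3 equiv), DMF, rt → 40 °C
Reagents that add atoms: iodomethane, CI
Why: Williamson O-methylation of the last free phenol, during which the depside carbonyl, set between two ortho substituents of ring A, is shielded from carbonate and phenoxide.

Step 11
Reactants: 19 the O-benzyl, O-methyl depside from step 10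
Product: 20 tert-butyl 4-{[2-hydroxy-4-methoxy-6-[(2-pentyl-1,3-dioxolan-2-yl)methyl]benzoyl]oxy}-2-methoxy-6-[(2-pentyl-1,3-dioxolan-2-yl)methyl]benzoate
Conditions: H2 (1 atm), Pd/C (10 wt% Pd), EtOAc, rt
Reagents that add atoms: none
Why: Catalytic hydrogenolysis cleaves the benzyl aryl ether and leaves the aryl ester, the dioxolanes and the tert-butyl ester untouched.

Step 12
Reactants: 20 the bis-ketal tert-butyl ester from step 11
Product: 21 4-{[2-hydroxy-4-methoxy-6-(2-oxoheptyl)benzoyl]oxy}-2-methoxy-6-(2-oxoheptyl)benzoic acid (target)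
Conditions: CF3CO2H/CH2Cl2/H2O (10:10:1), 0 °C → rt
Reagents that add atoms: water, O
Why: Acid removes the three remaining masks in one operation, the dioxolanes by ketal hydrolysis and the tert-butyl ester by alkyl–oxygen (AAL1) cleavage with loss of isobutene, while the aryl ester of the depside is stable to acid and the short, cold, aqueous treatment should avoid cyclodehydration of the keto acid to an isocoumarin.

**Compound list**

1 | 2,6-dimethyl-4H-pyran-4-one | CC1=CC(=O)C=C(C)O1 | starting material
2 | N-methoxy-N-methylhexanamide | CCCCCC(=O)N(C)OC | starting material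
3 | 2-methyl-6-(2-oxoheptyl)-4H-pyran-4-one | CCCCCC(=O)CC1=CC(=O)C=C(C)O1 | intermediate
4 | ethylene glycol | OCCO | starting material
5 | 2-methyl-6-[(2-pentyl-1,3-dioxolan-2-yl)methyl]-4H-pyran-4-one | CCCCCC1(CC2=CC(=O)C=C(C)O2)OCCO1 | intermediate
6 | di-tert-butyl dicarbonate | CC(C)(C)OC(=O)OC(=O)OC(C)(C)C | starting material
7 | tert-butyl 2-[4-oxo-6-[(2-pentyl-1,3-dioxolan-2-yl)methyl]-4H-pyran-2-yl]acetate | CCCCCC1(CC2=CC(=O)C=C(CC(=O)OC(C)(C)C)O2)OCCO1 | intermediate
8 | tert-butyl 3,5,7-trioxo-8-(2-pentyl-1,3-dioxolan-2-yl)octanoate | CCCCCC1(CC(=O)CC(=O)CC(=O)CC(=O)OC(C)(C)C)OCCO1 | intermediate (not isolated)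
9 | tert-butyl 2-hydroxy-4,6-dioxo-2-[(2-pentyl-1,3-dioxolan-2-yl)methyl]cyclohexane-1-carboxylate (two transient stereocentres, formed as a mixture and lost in the same flask) | CCCCCC1(CC2(O)CC(=O)CC(=O)C2C(=O)OC(C)(C)C)OCCO1 | intermediate (not isolated)
10 | tert-butyl 2,4-dihydroxy-6-[(2-pentyl-1,3-dioxolan-2-yl)methyl]benzoate | CCCCCC1(Cc2cc(O)cc(O)c2C(=O)OC(C)(C)C)OCCO1 | intermediate
11 | methyl 2,4-dihydroxy-6-methylbenzoate (methyl orsellinate) | COC(=O)c1c(C)cc(O)cc1O | starting material
12 | methyl 2-hydroxy-4-methoxy-6-methylbenzoate | COC(=O)c1c(C)cc(OC)cc1O | intermediate (not isolated)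
13 | methyl 2-(benzyloxy)-4-methoxy-6-methylbenzoate | COC(=O)c1c(C)cc(OC)cc1OCc1ccccc1 | intermediate
14 | methyl 2-(benzyloxy)-4-methoxy-6-(2-oxoheptyl)benzoate | CCCCCC(=O)Cc1cc(OC)cc(OCc2ccccc2)c1C(=O)OC | intermediate
15 | methyl 2-(benzyloxy)-4-methoxy-6-[(2-pentyl-1,3-dioxolan-2-yl)methyl]benzoate | CCCCCC1(Cc2cc(OC)cc(OCc3ccccc3)c2C(=O)OC)OCCO1 | intermediate
16 | 2-(benzyloxy)-4-methoxy-6-[(2-pentyl-1,3-dioxolan-2-yl)methyl]benzoic acid | CCCCCC1(Cc2cc(OC)cc(OCc3ccccc3)c2C(=O)O)OCCO1 | intermediate
17 | 2-(benzyloxy)-4-methoxy-6-[(2-pentyl-1,3-dioxolan-2-yl)methyl]benzoyl chloride | CCCCCC1(Cc2cc(OC)cc(OCc3ccccc3)c2C(=O)Cl)OCCO1 | intermediate (not isolated)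
18 | tert-butyl 4-{[2-(benzyloxy)-4-methoxy-6-[(2-pentyl-1,3-dioxolan-2-yl)methyl]benzoyl]oxy}-2-hydroxy-6-[(2-pentyl-1,3-dioxolan-2-yl)methyl]benzoate | CCCCCC1(Cc2cc(OC)cc(OCc3ccccc3)c2C(=O)Oc2cc(O)c(C(=O)OC(C)(C)C)c(CC3(CCCCC)OCCO3)c2)OCCO1 | intermediate
19 | tert-butyl 4-{[2-(benzyloxy)-4-methoxy-6-[(2-pentyl-1,3-dioxolan-2-yl)methyl]benzoyl]oxy}-2-methoxy-6-[(2-pentyl-1,3-dioxolan-2-yl)methyl]benzoate | CCCCCC1(Cc2cc(OC)cc(OCc3ccccc3)c2C(=O)Oc2cc(OC)c(C(=O)OC(C)(C)C)c(CC3(CCCCC)OCCO3)c2)OCCO1 | intermediate
20 | tert-butyl 4-{[2-hydroxy-4-methoxy-6-[(2-pentyl-1,3-dioxolan-2-yl)methyl]benzoyl]oxy}-2-methoxy-6-[(2-pentyl-1,3-dioxolan-2-yl)methyl]benzoate | CCCCCC1(Cc2cc(OC)cc(O)c2C(=O)Oc2cc(OC)c(C(=O)OC(C)(C)C)c(CC3(CCCCC)OCCO3)c2)OCCO1 | intermediate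
21 | 4-{[2-hydroxy-4-methoxy-6-(2-oxoheptyl)benzoyl]oxy}-2-methoxy-6-(2-oxoheptyl)benzoic acid | CCCCCC(=O)Cc1cc(OC)cc(O)c1C(=O)Oc1cc(CC(=O)CCCCC)c(C(=O)O)c(OC)c1 | target

**Count and risks**

Total steps: 12. Longest linear sequence: 8 steps (steps 1–4 then 9–12; the ring A branch, steps 5–8 then 9–12, is equally long).

Steps most likely to fail:

1. Step 4 (key step). The base may ionise the acetate methylene of 7 and so slow hydroxide addition to the ring. On forcing, retro-Claisen scission of the polyketo chain or closure in another mode could then compete. The fallback sets out from 5 and returns at 10; it opens the ring before the carboxyl carbon is attached. Ba(OH)2·8H2O in aqueous THF should convert 5 into 1-(2-pentyl-1,3-dioxolan-2-yl)heptane-2,4,6-trione F1. Its trianion (LiN(iPr)2, 3.3 equiv, THF, 0 °C) would be alkoxycarbonylated with di-tert-butyl dicarbonate 6 at the terminal methyl carbanion, the last formed and most reactive site. This gives triketo ester 8 directly, which is cyclised in dilute aqueous KOH at about pH 10 to 10.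

2. Step 3. Deprotonation may not stay at the methyl group: metalation of the ketal-flanked methylene would be followed by E1cB opening of the dioxolane, and a second alkoxycarbonylation of the product enolate is also possible. The fallback sets out from 1 and returns at 7; it reverses the order of the two lateral functionalisations so that the first deprotonation is on the symmetric pyrone. Pyrone 1 with LiN(SiMe3)2 (2.1 equiv) and dicarbonate 6 should give tert-butyl 2-(6-methyl-4-oxo-4H-pyran-2-yl)acetate F2. Its dianion (LiN(iPr)2, 2.1 equiv, THF, −78 °C) would be acylated at the methyl-derived terminus by amide 2 to give tert-butyl 2-[4-oxo-6-(2-oxoheptyl)-4H-pyran-2-yl]acetate F3. The ketone is then ketalised under aprotic Noyori conditions (Me3SiOCH2CH2OSiMe3, Me3SiOTf cat., CH2Cl2, −78 → −20 °C), which spare the tert-butyl ester, to reach 7.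

3. Step 10. Carbonate or phenoxide may transfer or remove the ring A acyl group, or alkylation of the hydrogen-bonded hydroxyl beside the tert-butyl ester may stay incomplete. The fallback sets out from 10 and returns at 19; it installs the methyl ether before the depside bond is made. Selective benzylation of the C4 hydroxyl of 10 (BnBr, K2CO3, acetone, rt) should give tert-butyl 4-(benzyloxy)-2-hydroxy-6-[(2-pentyl-1,3-dioxolan-2-yl)methyl]benzoate F4. Methylation (MeI, K2CO3, DMF, 50 °C) gives tert-butyl 4-(benzyloxy)-2-methoxy-6-[(2-pentyl-1,3-dioxolan-2-yl)methyl]benzoate F5. Hydrogenolysis (H2, Pd/C, EtOAc) gives tert-butyl 4-hydroxy-2-methoxy-6-[(2-pentyl-1,3-dioxolan-2-yl)methyl]benzoate F6. Its sodium phenoxide (NaH, THF) is then acylated with acid chloride 17, made from 16 as in step 9, to give 19.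

**Further compounds**

F1 | step 4 | 1-(2-pentyl-1,3-dioxolan-2-yl)heptane-2,4,6-trione | CCCCCC1(CC(=O)CC(=O)CC(C)=O)OCCO1
F2 | step 3 | tert-butyl 2-(6-methyl-4-oxo-4H-pyran-2-yl)acetate | CC1=CC(=O)C=C(CC(=O)OC(C)(C)C)O1
F3 | step 3 | tert-butyl 2-[4-oxo-6-(2-oxoheptyl)-4H-pyran-2-yl]acetate | CCCCCC(=O)CC1=CC(=O)C=C(CC(=O)OC(C)(C)C)O1
F4 | step 10 | tert-butyl 4-(benzyloxy)-2-hydroxy-6-[(2-pentyl-1,3-dioxolan-2-yl)methyl]benzoate | CCCCCC1(Cc2cc(OCc3ccccc3)cc(O)c2C(=O)OC(C)(C)C)OCCO1
F5 | step 10 | tert-butyl 4-(benzyloxy)-2-methoxy-6-[(2-pentyl-1,3-dioxolan-2-yl)methyl]benzoate | CCCCCC1(Cc2cc(OCc3ccccc3)cc(OC)c2C(=O)OC(C)(C)C)OCCO1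
F6 | step 10 | tert-butyl 4-hydroxy-2-methoxy-6-[(2-pentyl-1,3-dioxolan-2-yl)methyl]benzoate | CCCCCC1(Cc2cc(O)cc(OC)c2C(=O)OC(C)(C)C)OCCO1
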